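**Assumption:** the SMILES fixes the absolute configuration. In asbestinin numbering (C2 and C9 flank the THF oxygen, C3–O–C16 is the oxepane, butyrate on C11) it is 1S,2S,3S,9S,10R,11R,12R,14S,15R, and this numbering is used throughout.

## Retrosynthetic overview

1. Target ⇒ diol 36: the oxepane is closed last by C3–OH displacing a C16 triflate; the C11 butyrate comes from ketone 32, itself from hydroboration of the C11=C12 alkene of 29.
2. 29 ⇒ tetraene 28 by an intramolecular Diels–Alder reaction (bonds C1–C10 and C13–C14), forming the cyclohexene and the THF together and setting C1, C10 and C14.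
3. 28 ⇒ oxonene 20: the dienophile arm comes from a Julia–Kocienski coupling with sulfone 7 (which carries C15), the diene arm from an allylphosphonate olefination.
4. 20 ⇒ acyclic diene 19 by RCM; C3 from chelation-controlled Grignard addition; C2 from alkylation of dioxanone 13 under 1,3-induction from C9.
5. Stereochemistry is bought as (S)-trityl glycidyl ether (C9) and (S)-3-bromo-2-methylpropan-1-ol (C15). Ring order: oxonene → cyclohexene + THF (one step) → oxepane.

## Route

### Part A – sulfone 7 (carries C15)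

**Step 1**
Reactants: 1 (S)-3-bromo-2-methylpropan-1-ol; 2 1-phenyl-1H-tetrazole-5-thiol
Product: 3 (S)-2-methyl-3-[(1-phenyl-1H-tetrazol-5-yl)sulfanyl]propan-1-ol
Conditions: K2CO3, acetone, rt
Reagents that add atoms: 1-phenyl-1H-tetrazole-5-thiol, Sc1nnnn1-c1ccccc1
Why: SN2 S-alkylation at the primary bromide; the C15 stereocentre is not involved.

**Step 2**
Reactants: 3; 4 tert-butyldimethylsilyl chloride
Product: 5 (S)-5-{[3-(tert-butyldimethylsilyloxy)-2-methylpropyl]sulfanyl}-1-phenyl-1H-tetrazole
Conditions: TBSCl, imidazole, CH2Cl2, rt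
Reagents that add atoms: TBSCl, CC(C)(C)[Si](C)(C)Cl
Why: Routine silylation of the primary alcohol.

**Step 3**
Reactants: 5; 6 mCPBA
Product: 7 (S)-5-{[3-(tert-butyldimethylsilyloxy)-2-methylpropyl]sulfonyl}-1-phenyl-1H-tetrazole
Conditions: mCPBA (2.5 equiv), NaHCO3, CH2Cl2, 0 °C → rt
Reagents that add atoms: mCPBA, OOC(=O)c1cccc(Cl)c1
Why: Sulfide-to-sulfone oxidation; no alkene is present and the TBS ether survives buffered peracid.

### Part B – main line

**Step 4**
Reactants: 8 (S)-trityl glycidyl ether; 9 isopropenylmagnesium bromide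
Product: 10 (S)-4-methyl-1-(trityloxy)pent-4-en-2-ol
Conditions: CuI (10 mol%), THF, −30 → 0 °C
Reagents that add atoms: isopropenylmagnesium bromide, CC(=C)[Mg]Br
Why: Cu-catalysed epoxide opening at the terminal carbon; the C9 carbinol configuration is carried over from the glycidyl ether.

**Step 5**
Reactants: 10; 11 bromoacetic acid
Product: 12 2-{[(2S)-4-methyl-1-(trityloxy)pent-4-en-2-yl]oxy}acetic acid
Conditions: NaH (3 equiv), BrCH2CO2H, THF, 0 °C → rt
Reagents that add atoms: bromoacetic acid, OC(=O)CBr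
Why: Williamson etherification of the secondary alkoxide with sodium bromoacetate builds the C9–O–C2 ether; trityl cannot migrate (unlike a silyl group).

**Step 6**
Reactants: 12
Product: 13 (5S)-5-(2-methylprop-2-en-1-yl)-1,4-dioxan-2-one
Conditions: TsOH·H2O (cat.), MeOH–CH2Cl2, rt; then PPTS (cat.), PhMe, 60 °C
Reagents that add atoms: none
Why: Mild acid removes the trityl group and the freed primary alcohol lactonises to the six-membered dioxanone, which will relay C9 chirality to C2.

**Step 7**
Reactants: 13; 14 benzyl chloromethyl ether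
Product: 15 (3S,5S)-3-[(benzyloxy)methyl]-5-(2-methylprop-2-en-1-yl)-1,4-dioxan-2-one (3,5-trans)
Conditions: LiHMDS, THF, −78 °C; BnOCH2Cl, −78 → −40 °C
Reagents that add atoms: benzyl chloromethyl ether, ClCOCc1ccccc1
Why: Lactone enolate alkylation; axial attack on the half-chair enolate with the C5 side chain pseudo-equatorial is expected to give the 3,5-trans product, setting C2 (S), which corresponds to cis-2,9 in the later oxonene.

**Step 8**
Reactants: 15; 16 methyllithium
Product: 17 (3S,5S)-3-[(benzyloxy)methyl]-2-methyl-5-(2-methylprop-2-en-1-yl)-1,4-dioxan-2-ol (anomeric mixture, in equilibrium with the open hydroxy methyl ketone)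
Conditions: MeLi (1.05 equiv), THF, −78 °C; AcOH quench at −78 °C
Reagents that add atoms: methyllithium, [Li]C
Why: Mono-addition to the lactone stops at the stable tetrahedral intermediate, giving a masked α-alkoxy methyl ketone at C3.

**Step 9**
Reactants: 17; 18 but-3-en-1-ylmagnesium bromide
Product: 19 (2S,3S)-1-(benzyloxy)-2-{[(2S)-1-hydroxy-4-methylpent-4-en-2-yl]oxy}-3-methylhept-6-en-3-ol
Conditions: CH2=CHCH2CH2MgBr (4 equiv), THF, −78 → 0 °C
Reagents that add atoms: but-3-en-1-ylmagnesium bromide, C=CCC[Mg]Br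
Why: Cram-chelate addition to the ring-opened α-alkoxy ketone (Mg bridges C=O and the C2 ether oxygen, attack from the C2–H face) sets C3 (S).

**Step 10**
Reactants: 19
Product: 20 (2S,3S,6Z,9S)-2-[(benzyloxy)methyl]-9-(hydroxymethyl)-3,7-dimethyl-2,3,4,5,8,9-hexahydrooxonin-3-ol
Conditions: Grubbs II (5 mol%), CH2Cl2 (2 mM), 40 °C
Reagents that add atoms: none
Why: Ring-closing metathesis of the monosubstituted and 1,1-disubstituted alkenes gives the nine-membered ether; the ring enforces the (Z)-trisubstituted C6=C7 alkene.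

**Step 11**
Reactants: 20; 21 triethylsilyl triflate
Product: 22 bis-TES ether of 20 (primary C10–OTES, tertiary C3–OTES)
Conditions: TESOTf (2.5 equiv), 2,6-lutidine, CH2Cl2, −78 → 0 °C
Reagents that add atoms: TESOTf, CC[Si](CC)(CC)OS(=O)(=O)C(F)(F)F
Why: Silyl triflate caps both alcohols; the tertiary C3–OTES prevents lactol formation and retro-aldol in the aldehyde steps, and the primary TES is a latent C10 aldehyde.

**Step 12**
Reactants: 22
Product: 23 [(2S,3S,6Z,9S)-3,7-dimethyl-3-(triethylsilyloxy)-9-[(triethylsilyloxy)methyl]-2,3,4,5,8,9-hexahydrooxonin-2-yl]methanol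
Conditions: LiDBB, THF, −78 °C
Reagents that add atoms: none
Why: Dissolving-metal-type debenzylation frees C1–OH without touching the trisubstituted alkene or the silyl ethers.

**Step 13**
Reactants: 23
Product: 24 the corresponding C1 aldehyde (oxonine-2-carbaldehyde, same configuration)
Conditions: Dess–Martin periodinane, NaHCO3, CH2Cl2, 0 °C → rt
Reagents that add atoms: none
Why: Buffered DMP oxidation gives the α-alkoxy aldehyde without epimerising C2.

**Step 14**
Reactants: 24; 7
Product: 25 (2S,3S,6Z,9S)-2-[(1E,3R)-4-(tert-butyldimethylsilyloxy)-3-methylbut-1-en-1-yl]-3,7-dimethyl-3-(triethylsilyloxy)-9-[(triethylsilyloxy)methyl]-2,3,4,5,8,9-hexahydrooxonine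
Conditions: 7, KHMDS, DME, −78 °C; then 24, −78 °C → rt
Reagents that add atoms: sulfone 7, CC(C)(C)[Si](C)(C)OC[C@H](C)CS(=O)(=O)c1nnnn1-c1ccccc1
Why: Julia–Kocienski olefination gives the (E)-C1=C14 dienophile and brings in C15 (R) from the chiral pool.

**Step 15**
Reactants: 25
Product: 26 (2S,4Z,8S,9S)-9-[(1E,3R)-4-(tert-butyldimethylsilyloxy)-3-methylbut-1-en-1-yl]-4,8-dimethyl-8-(triethylsilyloxy)-2,3,6,7,8,9-hexahydrooxonine-2-carbaldehyde
Conditions: (COCl)2, DMSO, CH2Cl2, −78 → −40 °C; Et3N, → 0 °C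
Reagents that add atoms: none
Why: Swern conditions cleave and oxidise a primary TES ether directly to the aldehyde while the tertiary TES and primary TBS ethers remain.

**Step 16**
Reactants: 26; 27 diethyl (2-methylallyl)phosphonate
Product: 28 (2S,3S,6Z,9S)-2-[(1E,3R)-4-(tert-butyldimethylsilyloxy)-3-methylbut-1-en-1-yl]-3,7-dimethyl-9-[(1E)-3-methylbuta-1,3-dien-1-yl]-3-(triethylsilyloxy)-2,3,4,5,8,9-hexahydrooxonine
Conditions: 27, n-BuLi, THF–HMPA, −78 °C; then 26, −78 °C → rt
Reagents that add atoms: diethyl (2-methylallyl)phosphonate, CCOP(=O)(CC(C)=C)OCC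
Why: Horner–Wadsworth–Emmons reaction of the lithiated allylic phosphonate (α-attack, then elimination) gives the (E)-2-methyl-1,3-diene in one step.

**Step 17 (key step)**
Reactants: 28
Product: 29 tricyclic cyclohexene: cis-fused hexahydroisobenzofuran (H1/H10 cis; H1/H2 and H9/H10 trans) bridged C2-to-C9 by the (6Z)-oxonene; C11=C12(CH3) alkene; C14 bears (R)-CH(CH3)CH2OTBS trans to C2; C3–OTES
Conditions: PhMe (5 mM), BHT, 130 °C, sealed tube
Reagents that add atoms: none
Why: Intramolecular Diels–Alder reaction across the cis-2,9-oxonene; the ring forces the tether-endo transition state on the face away from the oxonene, giving the cis-fused adduct (C1, C10), and the (E)-dienophile places C15 trans to C2 (C14).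

**Step 18**
Reactants: 29; 30 hydrogen peroxide
Product: 31 11-epi alcohol (C11–OH on the convex face, trans to the C12 methyl; C12 R as in the target)
Conditions: BH3·THF (1.2 equiv), THF, 0 °C; then NaOH, H2O2
Reagents that add atoms: borane–THF (adds H), B.C1CCOC1; hydrogen peroxide, OO
Why: Syn hydroboration–oxidation of the cyclohexene from the convex face (anti to the THF carbons) puts boron on C11 and H on C12, setting C12.

**Step 19**
Reactants: 31
Product: 32 C11 ketone
Conditions: Dess–Martin periodinane, NaHCO3, CH2Cl2, 0 °C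
Reagents that add atoms: none
Why: Neutral oxidation removes the wrong C11 configuration without epimerising the adjacent C12 and C10 centres.

**Step 20**
Reactants: 32
Product: 33 11α-alcohol (C11 R; OH cis to the C12 methyl and to C9)
Conditions: NaBH4, MeOH, −20 °C
Reagents that add atoms: none
Why: Hydride attacks the ketone from the same convex face used in step 18, placing the hydroxyl on the concave face and setting C11.

**Step 21**
Reactants: 33; 34 butyric anhydride
Product: 35 C11 butyrate (C3–OTES, C16–OTBS intact)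
Conditions: (PrCO)2O, Et3N, DMAP, CH2Cl2, rt
Reagents that add atoms: butyric anhydride, CCCC(=O)OC(=O)CCC
Why: DMAP-catalysed acylation of the only free hydroxyl.

**Step 22**
Reactants: 35
Product: 36 diol (free tertiary C3–OH and primary C16–OH)
Conditions: HF·pyridine, pyridine–THF, 0 °C → rt
Reagents that add atoms: none
Why: Global desilylation; the butyrate and the alkene are stable to buffered HF.

**Step 23**
Reactants: 36
Product: 37 4-deoxyasbestinin C
Conditions: Tf2O (1.1 equiv), 2,6-lutidine, CH2Cl2, −78 → 0 °C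
Reagents that add atoms: none
Why: The primary alcohol is triflated selectively and the nearby tertiary C3–OH displaces it (intramolecular Williamson-type etherification) to close the oxepane; no stereocentre is touched.

**Stereocentre audit:** C9 and C15 are bought (8 and 1). C2 is set in step 7, C3 in step 9, C1/C10/C14 in step 17, C12 in step 18 and C11 in step 20. The C6=C7 (Z) geometry is set in step 10.

## Compound list

1 | (S)-3-bromo-2-methylpropan-1-ol | OC[C@H](C)CBr | starting material
2 | 1-phenyl-1H-tetrazole-5-thiol | Sc1nnnn1-c1ccccc1 | starting material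
3 | (S)-2-methyl-3-[(1-phenyl-1H-tetrazol-5-yl)sulfanyl]propan-1-ol | OC[C@H](C)CSc1nnnn1-c1ccccc1 | intermediate
4 | tert-butyldimethylsilyl chloride | CC(C)(C)[Si](C)(C)Cl | starting material
5 | (S)-5-{[3-(TBSO)-2-methylpropyl]sulfanyl}-1-phenyl-1H-tetrazole | CC(C)(C)[Si](C)(C)OC[C@H](C)CSc1nnnn1-c1ccccc1 | intermediate
6 | mCPBA | OOC(=O)c1cccc(Cl)c1 | starting material
7 | (S)-5-{[3-(TBSO)-2-methylpropyl]sulfonyl}-1-phenyl-1H-tetrazole | CC(C)(C)[Si](C)(C)OC[C@H](C)CS(=O)(=O)c1nnnn1-c1ccccc1 | intermediate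
8 | (S)-trityl glycidyl ether | C(OC[C@@H]1CO1)(c1ccccc1)(c1ccccc1)c1ccccc1 | starting material
9 | isopropenylmagnesium bromide | CC(=C)[Mg]Br | starting material
10 | (S)-4-methyl-1-(trityloxy)pent-4-en-2-ol | CC(=C)C[C@H](O)COC(c1ccccc1)(c1ccccc1)c1ccccc1 | intermediate
11 | bromoacetic acid | OC(=O)CBr | starting material
12 | 2-{[(2S)-4-methyl-1-(trityloxy)pent-4-en-2-yl]oxy}acetic acid | CC(=C)C[C@H](OCC(=O)O)COC(c1ccccc1)(c1ccccc1)c1ccccc1 | intermediate
13 | (5S)-5-(2-methylprop-2-en-1-yl)-1,4-dioxan-2-one | O=C1CO[C@@H](CC(C)=C)CO1 | intermediate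
14 | benzyl chloromethyl ether | ClCOCc1ccccc1 | starting material
15 | (3S,5S)-3-[(benzyloxy)methyl]-5-(2-methylprop-2-en-1-yl)-1,4-dioxan-2-one | O=C1[C@H](COCc2ccccc2)O[C@@H](CC(C)=C)CO1 | intermediate
16 | methyllithium | [Li]C | starting material
17 | (3S,5S)-3-[(benzyloxy)methyl]-2-methyl-5-(2-methylprop-2-en-1-yl)-1,4-dioxan-2-ol (lactol) | CC1(O)[C@H](COCc2ccccc2)O[C@@H](CC(C)=C)CO1 | intermediate
18 | but-3-en-1-ylmagnesium bromide | C=CCC[Mg]Br | starting material
19 | (2S,3S)-1-(benzyloxy)-2-{[(2S)-1-hydroxy-4-methylpent-4-en-2-yl]oxy}-3-methylhept-6-en-3-ol | OC[C@H](CC(C)=C)O[C@@H](COCc1ccccc1)[C@@](C)(O)CCC=C | intermediate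
20 | (2S,3S,6Z,9S)-2-[(benzyloxy)methyl]-9-(hydroxymethyl)-3,7-dimethyl-2,3,4,5,8,9-hexahydrooxonin-3-ol | OC[C@@H]1C/C(C)=C\CC[C@](C)(O)[C@H](COCc2ccccc2)O1 | intermediate
21 | triethylsilyl trifluoromethanesulfonate | CC[Si](CC)(CC)OS(=O)(=O)C(F)(F)F | starting material
22 | bis-TES ether of 20 | CC[Si](CC)(CC)OC[C@@H]1C/C(C)=C\CC[C@](C)(O[Si](CC)(CC)CC)[C@H](COCc2ccccc2)O1 | intermediate
23 | C1 primary alcohol (debenzylated 22) | CC[Si](CC)(CC)OC[C@@H]1C/C(C)=C\CC[C@](C)(O[Si](CC)(CC)CC)[C@H](CO)O1 | intermediate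
24 | C1 aldehyde | CC[Si](CC)(CC)OC[C@@H]1C/C(C)=C\CC[C@](C)(O[Si](CC)(CC)CC)[C@H](C=O)O1 | intermediate
25 | oxonene with the (1E,3R)-4-(TBSO)-3-methylbut-1-enyl dienophile arm | CC[Si](CC)(CC)OC[C@@H]1C/C(C)=C\CC[C@](C)(O[Si](CC)(CC)CC)[C@H](/C=C/[C@@H](C)CO[Si](C)(C)C(C)(C)C)O1 | intermediate
26 | C10 aldehyde | O=C[C@@H]1C/C(C)=C\CC[C@](C)(O[Si](CC)(CC)CC)[C@H](/C=C/[C@@H](C)CO[Si](C)(C)C(C)(C)C)O1 | intermediate
27 | diethyl (2-methylallyl)phosphonate | CCOP(=O)(CC(C)=C)OCC | starting material
28 | tetraene (Diels–Alder substrate) | C=C(C)/C=C/[C@@H]1C/C(C)=C\CC[C@](C)(O[Si](CC)(CC)CC)[C@H](/C=C/[C@@H](C)CO[Si](C)(C)C(C)(C)C)O1 | intermediate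
29 | Diels–Alder adduct (tricyclic C11=C12 alkene) | CC1=C[C@@H]2[C@H]([C@@H](C1)[C@@H](C)CO[Si](C)(C)C(C)(C)C)[C@@H]3O[C@H]2C/C(C)=C\CC[C@]3(C)O[Si](CC)(CC)CC | intermediate
30 | hydrogen peroxide | OO | starting material
31 | 11-epi alcohol | C[C@H]1[C@H](O)[C@@H]2[C@H]([C@@H](C1)[C@@H](C)CO[Si](C)(C)C(C)(C)C)[C@@H]3O[C@H]2C/C(C)=C\CC[C@]3(C)O[Si](CC)(CC)CC | intermediate
32 | C11 ketone | C[C@H]1C(=O)[C@@H]2[C@H]([C@@H](C1)[C@@H](C)CO[Si](C)(C)C(C)(C)C)[C@@H]3O[C@H]2C/C(C)=C\CC[C@]3(C)O[Si](CC)(CC)CC | intermediate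
33 | 11α-alcohol (natural C11) | C[C@H]1[C@@H](O)[C@@H]2[C@H]([C@@H](C1)[C@@H](C)CO[Si](C)(C)C(C)(C)C)[C@@H]3O[C@H]2C/C(C)=C\CC[C@]3(C)O[Si](CC)(CC)CC | intermediate
34 | butyric anhydride | CCCC(=O)OC(=O)CCC | starting material
35 | C11 butyrate, bis-silyl ether | C[C@H]1[C@@H](OC(=O)CCC)[C@@H]2[C@H]([C@@H](C1)[C@@H](C)CO[Si](C)(C)C(C)(C)C)[C@@H]3O[C@H]2C/C(C)=C\CC[C@]3(C)O[Si](CC)(CC)CC | intermediate
36 | C3,C16-diol butyrate | C[C@H]1[C@@H](OC(=O)CCC)[C@@H]2[C@H]([C@@H](C1)[C@@H](C)CO)[C@@H]3O[C@H]2C/C(C)=C\CC[C@]3(C)O | intermediate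
37 | 4-deoxyasbestinin C | CCCC(=O)O[C@H]1[C@@H]2[C@@H]3[C@@H](C[C@H]1C)[C@@H](C)CO[C@@]1(C)CC/C=C(/C)C[C@@H]2O[C@@H]31 | target

## Step count and main risks

Total steps: 23 (3 for sulfone 7, 20 on the main line).
Longest linear sequence: 20 steps (steps 4–23, from (S)-trityl glycidyl ether 8).

Three steps most likely to fail, each with a fallback that changes the approach:

1. **Step 7, dioxanone alkylation.** The 1,3-induction from a single C5 alkyl group may give only modest trans selectivity. Fallback: buy C2 instead of inducing it, by SN2 etherification of the alkoxide of a 1-O-benzyl analogue of 10 with methyl (R)-3-(benzyloxy)-2-(triflyloxy)propanoate (from O-benzyl-D-serine, inversion gives 2S). Then carry out the same MeLi and butenyl Grignard sequence on the ester.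

2. **Step 17, thermal Diels–Alder with an unactivated dienophile.** The rate and the cis-fused selectivity are the main uncertainty because the dienophile has no activating group. Fallback: use an acetyl-activated dienophile (Wittig of 24 with Ph3P=CHC(O)CH3), which should cyclise near room temperature. C15 is then built after the cycloaddition by methylenation of the C15 ketone, hydroboration and oxepane closure, correcting C15 if needed by hydrogenating a 15-methylene oxepane from the convex face.

3. **Step 18, hydroboration of C11=C12 in the presence of C6=C7.** Both alkenes are trisubstituted, so chemoselectivity is uncertain. Fallback: bring the C11 oxygen in with the diene, using an α-methoxy-2-methylallyl phosphine oxide in step 16 to give a 2-methoxydiene. The Diels–Alder adduct is then an enol ether, and mild hydrolysis with convex-face protonation gives ketone 32 directly without any borane.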